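**Retrosynthetic overview**

1. Target 23 is a (2S)-flavanone (ring A: 5-OH, 7-OMe, 8-prenyl; ring B: 3′-OH, 4′-OMe; ring C: the pyranone). The last operation frees O5 and O3′ from the methyl/MOM-protected flavanone 22 with BCl3.
2. Key disconnection: ring C is closed through the C4–C4a bond, with O1–C8a made in the same flask. The potassium alkoxide of the (S)-β-hydroxy amide 17 (C2, C3, C4 and ring B) adds to aryne 19 (ring A, C4a≡C8a, from silyl triflate 11), and the C4a carbanion then adds to the amide carbon.
3. Enabling feature: on ring A the oxygen O5 sits ortho to C4a and O1 sits on the neighbouring C8a. An aryne C4a≡C8a polarized by O5 therefore takes the oxygen nucleophile at C8a and carries its charge at C4a, 1,5 to the amide carbon C4 across the O1–C2–C3 tether (six-membered ring C).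
4. Fragments: 11 from 3,5-dimethoxyphenol by two carbamate-directed ortho metalations run in one flask (SiMe3 at the future C4a, prenyl at the future C8); 17 from methyl 3-hydroxy-4-methoxybenzoate by Claisen condensation and Noyori asymmetric transfer hydrogenation, which sets C2.
5. Ring order: rings A and B are bought; ring C is the only ring formed, in step 7.

Key step: step 7

Remark: the SMILES encodes the (2S) enantiomer and C2 is the only stereocenter; prenyl means 3-methylbut-2-en-1-yl; the O5 methyl and O3′ MOM groups are temporary and leave in step 8.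

**Step 1**
Reactants: 1 3,5-dimethoxyphenol
Product: 2 3,5-dimethoxyphenyl N-(propan-2-yl)carbamate
Conditions: i-PrNCO, Et3N (cat.), CH2Cl2, rt
Reagents that add atoms: isopropyl isocyanate, CC(C)N=C=O
Why: Base-catalysed carbamoylation (addition of the phenol O–H across the isocyanate) gives an N–H carbamate that is a strong ortho-directing group and can later be removed by elimination; no stereocenter is involved.

**Step 2**
Reactants: 2 3,5-dimethoxyphenyl N-(propan-2-yl)carbamate; 3 1-bromo-3-methylbut-2-ene (prenyl bromide)
Product: 9 3,5-dimethoxy-2-(3-methylbut-2-en-1-yl)-6-(trimethylsilyl)phenyl N-(propan-2-yl)carbamate, via N-silyl carbamate 4 (not isolated), via first aryllithium 5 (not isolated), via disilyl carbamate 6 (not isolated), via second aryllithium 7 (not isolated), via N-silyl prenyl carbamate 8 (not isolated)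
Conditions: TBSOTf, TMEDA, Et2O, 0 °C to rt; n-BuLi, TMEDA, −78 °C; TMSCl (1.05 equiv), −78 to −40 °C; n-BuLi (1.3 equiv), −78 °C; CuBr·SMe2 (cat.), 3, −78 to 0 °C; aq NaHSO4
Reagents that add atoms: chlorotrimethylsilane, C[Si](C)(C)Cl
Why: Two successive directed ortho metalations in one flask: after in situ N-silylation, which stops the carbamate from eliminating, the carbamate oxygen and a flanking methoxy group direct n-BuLi first to one of the two carbons that lie between them (trapped by TMSCl to give 6, whose N-silyl group stays in place) and then to the other, the second aryllithium 7 undergoes copper-catalysed allylic substitution on prenyl bromide at its primary carbon (SN2 rather than SN2′), and the single acidic work-up cleaves the N–Si bond.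

**Step 3**
Reactants: 9 3,5-dimethoxy-2-(3-methylbut-2-en-1-yl)-6-(trimethylsilyl)phenyl N-(propan-2-yl)carbamate
Product: 11 3,5-dimethoxy-2-(3-methylbut-2-en-1-yl)-6-(trimethylsilyl)phenyl trifluoromethanesulfonate, via phenol 10 (not isolated)
Conditions: DBU, Et2NH, MeCN, 40 °C; then PhNTf2, rt
Reagents that add atoms: N-phenylbis(trifluoromethanesulfonimide), O=S(=O)(N(c1ccccc1)S(=O)(=O)C(F)(F)F)C(F)(F)F
Why: E1cB cleavage of the N–H carbamate (DBU removes the N–H proton, the phenoxide leaves and Et2NH traps the isocyanate as a urea) frees the hindered phenoxide of 10, which is sulfonylated in the same pot by PhNTf2 to the ortho-silylaryl triflate.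

**Step 4**
Reactants: 12 methyl 3-hydroxy-4-methoxybenzoate
Product: 13 methyl 4-methoxy-3-(methoxymethoxy)benzoate
Conditions: MOMCl, i-Pr2NEt, CH2Cl2, 0 °C to rt
Reagents that add atoms: chloromethyl methyl ether, COCCl
Why: O-Alkylation of the phenol by MOMCl gives an acetal that withstands the enolate, hydride-transfer, KH and fluoride chemistry ahead and is cleaved together with the O5 methyl ether at the end.

**Step 5**
Reactants: 13 methyl 4-methoxy-3-(methoxymethoxy)benzoate; 14 N,N-dimethylacetamide
Product: 16 3-[4-methoxy-3-(methoxymethoxy)phenyl]-N,N-dimethyl-3-oxopropanamide, via lithium enolate 15 (not isolated)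
Conditions: 14, LiN(i-Pr)2 (2.2 equiv each), THF, −78 °C; then 13, −78 to 0 °C; aq HCl to pH 5
Reagents that add atoms: none
Why: Crossed Claisen condensation: lithium enolate 15 is acylated on carbon by the non-enolisable aryl ester, and the excess enolate drives the equilibrium by deprotonating the β-keto amide, which is released on acidification.

**Step 6**
Reactants: 16 3-[4-methoxy-3-(methoxymethoxy)phenyl]-N,N-dimethyl-3-oxopropanamide
Product: 17 (3S)-3-hydroxy-3-[4-methoxy-3-(methoxymethoxy)phenyl]-N,N-dimethylpropanamide
Conditions: RuCl[(S,S)-TsDPEN](p-cymene) (1 mol %), HCO2H/Et3N (5:2), EtOAc, 40 °C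
Reagents that add atoms: none
Why: Noyori asymmetric transfer hydrogenation of an aryl ketone: the ruthenium hydride of the (S,S)-TsDPEN complex delivers H to the carbonyl face fixed by the CH–π contact between the aryl group and the p-cymene ligand, the sense that turns acetophenone into (S)-1-phenylethanol, which sets the carbinol carbon (future C2) as S because aryl outranks CH2C(O)NMe2.

**Step 7**
Reactants: 11 3,5-dimethoxy-2-(3-methylbut-2-en-1-yl)-6-(trimethylsilyl)phenyl trifluoromethanesulfonate; 17 (3S)-3-hydroxy-3-[4-methoxy-3-(methoxymethoxy)phenyl]-N,N-dimethylpropanamide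
Product: 22 (2S)-5,7-dimethoxy-2-[4-methoxy-3-(methoxymethoxy)phenyl]-8-(3-methylbut-2-en-1-yl)-2,3-dihydro-4H-chromen-4-one, via potassium alkoxide 18 (not isolated), via aryne 19 (not isolated), via aryl potassium 20 (not isolated), via aminal alkoxide 21 (not isolated)
Conditions: KH (1.05 equiv), THF, 0 °C; then KF, 18-crown-6 (3 equiv each), slow addition of 11 (1.3 equiv), 0 °C to rt; then cold 0.5 M aq HCl
Reagents that add atoms: none
Why: Proposed new method: the potassium alkoxide 18 adds through oxygen to the strained triple bond of aryne 19 (freed from 11 by fluoride attack on silicon and loss of triflate) at the carbon meta to the neighbouring ring A methoxy group, so that the charge of aryl potassium 20 lies on the carbon between that methoxy group and the new ether oxygen (future C4a), and this carbanion then adds to the amide carbonyl to form the C4–C4a bond. Ring C closes by a 6-exo-trig anionic acyl addition that stops at aminal alkoxide 21, which cannot expel dimethylamide, so the base-labile β-aryloxy ketone is only unveiled by the cold acidic quench. The closest known reaction types are the fluoride-induced aryne annulation of ortho-hydroxyaryl esters to xanthones (intermolecular O-arylation, then capture of the aryl anion by the tethered acyl group) and the Parham cyclization of ortho-metalated aryl ethers onto tethered tertiary amides to chroman-4-ones; new here is an aliphatic alkoxide that carries the tethered amide. No stereocenter is formed: C2 comes from 17 with retention because only its O–H bond reacts, the tertiary amide makes retro-aldol cleavage of 18 unfavourable, and the absence of a free ketone in the basic flask blocks retro-oxa-Michael scrambling. The step needs O-attack at the aryne carbon next to the prenyl group, which the inductive polarization of the aryne by the ortho oxygen O5 should secure against the small steric bias of the alkyl neighbour, and it needs carbonyl addition to outrun proton capture, which the preformed alkoxide in aprotic THF should secure.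

**Step 8**
Reactants: 22 (2S)-5,7-dimethoxy-2-[4-methoxy-3-(methoxymethoxy)phenyl]-8-(3-methylbut-2-en-1-yl)-2,3-dihydro-4H-chromen-4-one
Product: 23 (2S)-5-hydroxy-2-(3-hydroxy-4-methoxyphenyl)-7-methoxy-8-(3-methylbut-2-en-1-yl)-2,3-dihydro-4H-chromen-4-one
Conditions: BCl3 (1 M in CH2Cl2, 4 equiv), CH2Cl2, −78 to −20 °C; then aq NaHCO3
Reagents that add atoms: none
Why: Chelation-controlled ether cleavage: BCl3 bridges the C4 carbonyl and the peri O5 methyl ether in a six-membered chelate so that chloride removes only this methyl group, the MOM acetal at O3′ is cleaved by the same Lewis acid, the O7 and O4′ methyl ethers lack such activation, and the low temperature and basic quench should protect the prenyl alkene and the C2 stereocenter, which is not touched.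

**Compound list**

1 | 3,5-dimethoxyphenol | COc1cc(O)cc(OC)c1 | starting material
2 | 3,5-dimethoxyphenyl N-(propan-2-yl)carbamate | COc1cc(OC(=O)NC(C)C)cc(OC)c1 | intermediate
3 | 1-bromo-3-methylbut-2-ene (prenyl bromide) | CC(C)=CCBr | starting material
4 | 3,5-dimethoxyphenyl N-(tert-butyldimethylsilyl)-N-(propan-2-yl)carbamate | COc1cc(OC(=O)N(C(C)C)[Si](C)(C)C(C)(C)C)cc(OC)c1 | intermediate
5 | 2-lithio derivative of 4 (lithium between the carbamate and a methoxy group) | COc1cc(OC)c([Li])c(OC(=O)N(C(C)C)[Si](C)(C)C(C)(C)C)c1 | intermediate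
6 | 3,5-dimethoxy-2-(trimethylsilyl)phenyl N-(tert-butyldimethylsilyl)-N-(propan-2-yl)carbamate | COc1cc(OC)c([Si](C)(C)C)c(OC(=O)N(C(C)C)[Si](C)(C)C(C)(C)C)c1 | intermediate
7 | 6-lithio derivative of 6 | COc1cc(OC)c([Si](C)(C)C)c(OC(=O)N(C(C)C)[Si](C)(C)C(C)(C)C)c1[Li] | intermediate
8 | 3,5-dimethoxy-2-(3-methylbut-2-en-1-yl)-6-(trimethylsilyl)phenyl N-(tert-butyldimethylsilyl)-N-(propan-2-yl)carbamate | COc1cc(OC)c([Si](C)(C)C)c(OC(=O)N(C(C)C)[Si](C)(C)C(C)(C)C)c1CC=C(C)C | intermediate
9 | 3,5-dimethoxy-2-(3-methylbut-2-en-1-yl)-6-(trimethylsilyl)phenyl N-(propan-2-yl)carbamate | COc1cc(OC)c([Si](C)(C)C)c(OC(=O)NC(C)C)c1CC=C(C)C | intermediate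
10 | 3,5-dimethoxy-2-(3-methylbut-2-en-1-yl)-6-(trimethylsilyl)phenol | COc1cc(OC)c([Si](C)(C)C)c(O)c1CC=C(C)C | intermediate
11 | 3,5-dimethoxy-2-(3-methylbut-2-en-1-yl)-6-(trimethylsilyl)phenyl trifluoromethanesulfonate | COc1cc(OC)c([Si](C)(C)C)c(OS(=O)(=O)C(F)(F)F)c1CC=C(C)C | intermediate
12 | methyl 3-hydroxy-4-methoxybenzoate | COC(=O)c1ccc(OC)c(O)c1 | starting material
13 | methyl 4-methoxy-3-(methoxymethoxy)benzoate | COC(=O)c1ccc(OC)c(OCOC)c1 | intermediate
14 | N,N-dimethylacetamide | CC(=O)N(C)C | starting material
15 | lithium 1-(dimethylamino)ethenolate | C=C(O[Li])N(C)C | intermediate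
16 | 3-[4-methoxy-3-(methoxymethoxy)phenyl]-N,N-dimethyl-3-oxopropanamide | CN(C)C(=O)CC(=O)c1ccc(OC)c(OCOC)c1 | intermediate
17 | (3S)-3-hydroxy-3-[4-methoxy-3-(methoxymethoxy)phenyl]-N,N-dimethylpropanamide | CN(C)C(=O)C[C@H](O)c1ccc(OC)c(OCOC)c1 | intermediate
18 | potassium alkoxide of 17 | CN(C)C(=O)C[C@H](O[K])c1ccc(OC)c(OCOC)c1 | intermediate
19 | 3,5-dimethoxy-6-(3-methylbut-2-en-1-yl)benzyne (1,2-didehydrobenzene) | COC1=C(CC=C(C)C)C#CC(OC)=C1 | intermediate
20 | (3S)-3-[3,5-dimethoxy-6-(3-methylbut-2-en-1-yl)-2-potassiophenoxy]-3-[4-methoxy-3-(methoxymethoxy)phenyl]-N,N-dimethylpropanamide | COc1ccc([C@H](CC(=O)N(C)C)Oc2c([K])c(OC)cc(OC)c2CC=C(C)C)cc1OCOC | intermediate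
21 | potassium (2S)-4-(dimethylamino)-5,7-dimethoxy-2-[4-methoxy-3-(methoxymethoxy)phenyl]-8-(3-methylbut-2-en-1-yl)chroman-4-olate (both C4 epimers) | COc1ccc([C@@H]2CC(O[K])(N(C)C)c3c(OC)cc(OC)c(CC=C(C)C)c3O2)cc1OCOC | intermediate
22 | (2S)-5,7-dimethoxy-2-[4-methoxy-3-(methoxymethoxy)phenyl]-8-(3-methylbut-2-en-1-yl)-2,3-dihydro-4H-chromen-4-one | COc1ccc([C@@H]2CC(=O)c3c(OC)cc(OC)c(CC=C(C)C)c3O2)cc1OCOC | intermediate
23 | (2S)-5-hydroxy-2-(3-hydroxy-4-methoxyphenyl)-7-methoxy-8-(3-methylbut-2-en-1-yl)-2,3-dihydro-4H-chromen-4-one | COc1ccc([C@@H]2CC(=O)c3c(O)cc(OC)c(CC=C(C)C)c3O2)cc1O | target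

**Step count and risks**

Total steps: 8. Longest linear sequence: 5 (steps 1, 2, 3, 7, 8); the branch of steps 4, 5, 6 joins in step 7.

Steps most likely to fail:

1. Step 7 (bears the proposed method). What may go wrong:
   - proton capture by the aryl anion before it reaches the amide, or 1,5-proton abstraction from C3 followed by β-elimination of the aryloxide;
   - oxygen attack at the wrong aryne carbon because of crowding by the prenyl group;
   - sulfonyl transfer from the triflate to the alkoxide;
   - slow retro-aldol erosion of the configuration of the alkoxide.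

   Fallback (known chemistry, ring C closed through O1–C2 instead): it sets out from 11 and 13 and comes back at 22. Aryne 19 is generated from 11 (CsF, THF, sealed tube, 125 °C) in the presence of acetic acid and inserts into its C–O bond (carboxylate O-arylation, then acyl shift to the aryl anion), which by the same O5-controlled regiochemistry should give 1-[2-hydroxy-4,6-dimethoxy-3-(3-methylbut-2-en-1-yl)phenyl]ethan-1-one F1. Ester 13 is reduced (LiAlH4, THF) to [4-methoxy-3-(methoxymethoxy)phenyl]methanol F2 and oxidised (MnO2, CH2Cl2) to 4-methoxy-3-(methoxymethoxy)benzaldehyde F3. Claisen–Schmidt condensation of F1 with F3 (KOH, EtOH) gives (E)-1-[2-hydroxy-4,6-dimethoxy-3-(3-methylbut-2-en-1-yl)phenyl]-3-[4-methoxy-3-(methoxymethoxy)phenyl]prop-2-en-1-one F4. Enantioselective intramolecular oxa-Michael addition under a quinidine- or quinine-derived bifunctional thiourea catalyst, whichever leads to the (2S)-flavanone (the organocatalytic chalcone-to-flavanone closure, with preparative chiral HPLC of the base-cyclised racemate as a backstop), then gives 22.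

2. Step 8. What may go wrong: addition of hydrogen chloride to, or cationic cyclisation of, the prenyl alkene under the boron halide; Lewis-acid ring opening at O1–C2 that erodes the S configuration; over-dealkylation at O4′ once O3′ is bound to boron.

   Fallback: the deprotection is split into an acetal solvolysis and a nucleophilic dealkylation, so that no boron halide meets the alkene. It sets out from 22 and comes back at 23. HCl (2 M) in MeOH at 40 °C methanolyses the MOM acetal to (2S)-2-(3-hydroxy-4-methoxyphenyl)-5,7-dimethoxy-8-(3-methylbut-2-en-1-yl)-2,3-dihydro-4H-chromen-4-one F5. MgI2·OEt2 (THF/toluene, 60 °C) then removes only the O5 methyl group by SN2 attack of iodide inside a neutral magnesium chelate of the C4 carbonyl and O5, which should give 23.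

3. Step 2. What may go wrong: consumption of the second portion of n-BuLi by residual silyl electrophile, sluggish or misdirected second metalation of the crowded silyl carbamate in the salt-laden mixture (competing deprotonation between the two methoxy groups), loss of the N-silyl protection before the second metalation, and SN2′ capture that would give the reverse-prenyl isomer.

   Fallback: the two metalations are run as separate operations with isolation in between and in the reverse order, so that the carbon–carbon bond is made on the uncrowded ring and only the small silyl electrophile has to enter the crowded position. It sets out from 2 and comes back at 9. Carbamate 2 is N-silylated with TBSOTf/TMEDA and lithiated (4, then 5), and aryllithium 5 is allylated with 3 (CuBr·SMe2 cat.) to 3,5-dimethoxy-2-(3-methylbut-2-en-1-yl)phenyl N-(tert-butyldimethylsilyl)-N-(propan-2-yl)carbamate F6. Aqueous NaHSO4 work-up gives 3,5-dimethoxy-2-(3-methylbut-2-en-1-yl)phenyl N-(propan-2-yl)carbamate F7, which is purified. In a second operation F7 is N-silylated in situ with TMSOTf/TMEDA (Et2O, 0 °C to rt) to 3,5-dimethoxy-2-(3-methylbut-2-en-1-yl)phenyl N-(propan-2-yl)-N-(trimethylsilyl)carbamate F8. Lithiation at the free ortho position (n-BuLi, TMEDA, −78 °C) gives 6-lithio-3,5-dimethoxy-2-(3-methylbut-2-en-1-yl)phenyl N-(propan-2-yl)-N-(trimethylsilyl)carbamate F9. TMSCl then gives 3,5-dimethoxy-2-(3-methylbut-2-en-1-yl)-6-(trimethylsilyl)phenyl N-(propan-2-yl)-N-(trimethylsilyl)carbamate F10, whose N–Si bond is cleaved on aqueous work-up to give 9.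

**Further compounds**

F1 | step 7 | 1-[2-hydroxy-4,6-dimethoxy-3-(3-methylbut-2-en-1-yl)phenyl]ethan-1-one | COc1cc(OC)c(C(C)=O)c(O)c1CC=C(C)C
F2 | step 7 | [4-methoxy-3-(methoxymethoxy)phenyl]methanol | COCOc1cc(CO)ccc1OC
F3 | step 7 | 4-methoxy-3-(methoxymethoxy)benzaldehyde | COCOc1cc(C=O)ccc1OC
F4 | step 7 | (E)-1-[2-hydroxy-4,6-dimethoxy-3-(3-methylbut-2-en-1-yl)phenyl]-3-[4-methoxy-3-(methoxymethoxy)phenyl]prop-2-en-1-one | COc1cc(OC)c(C(=O)/C=C/c2ccc(OC)c(OCOC)c2)c(O)c1CC=C(C)C
F5 | step 8 | (2S)-2-(3-hydroxy-4-methoxyphenyl)-5,7-dimethoxy-8-(3-methylbut-2-en-1-yl)-2,3-dihydro-4H-chromen-4-one | COc1ccc([C@@H]2CC(=O)c3c(OC)cc(OC)c(CC=C(C)C)c3O2)cc1O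
F6 | step 2 | 3,5-dimethoxy-2-(3-methylbut-2-en-1-yl)phenyl N-(tert-butyldimethylsilyl)-N-(propan-2-yl)carbamate | COc1cc(OC)c(CC=C(C)C)c(OC(=O)N(C(C)C)[Si](C)(C)C(C)(C)C)c1
F7 | step 2 | 3,5-dimethoxy-2-(3-methylbut-2-en-1-yl)phenyl N-(propan-2-yl)carbamate | COc1cc(OC)c(CC=C(C)C)c(OC(=O)NC(C)C)c1
F8 | step 2 | 3,5-dimethoxy-2-(3-methylbut-2-en-1-yl)phenyl N-(propan-2-yl)-N-(trimethylsilyl)carbamate | COc1cc(OC)c(CC=C(C)C)c(OC(=O)N(C(C)C)[Si](C)(C)C)c1
F9 | step 2 | 6-lithio-3,5-dimethoxy-2-(3-methylbut-2-en-1-yl)phenyl N-(propan-2-yl)-N-(trimethylsilyl)carbamate | COc1cc(OC)c(CC=C(C)C)c(OC(=O)N(C(C)C)[Si](C)(C)C)c1[Li]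
F10 | step 2 | 3,5-dimethoxy-2-(3-methylbut-2-en-1-yl)-6-(trimethylsilyl)phenyl N-(propan-2-yl)-N-(trimethylsilyl)carbamate | COc1cc(OC)c(CC=C(C)C)c(OC(=O)N(C(C)C)[Si](C)(C)C)c1[Si](C)(C)C
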